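**Overview**

- Retrosynthesis: the three aryl methyl ethers are traced back first; the lactone ring is then cut at O1–C2 and C3=C4 (salicylaldehyde plus a two-carbon ylide), followed by the C–CHO bond. The last cut is the biaryl bond between flavone C6 and coumarin C8, with the coumarin benzene ring taken back to cyclohexane-1,3-dione.
- Enabling feature: coumarin C8 lies between C7–OH and C8a–O1, so it is C2 of a resorcinol and corresponds to the nucleophilic C2 of cyclohexane-1,3-dione. The derived 2-arylresorcinol has equivalent C4 and C6, so formylation and lactone closure can only give the 7-hydroxy-8-aryl coumarin.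
- Forward order: flavone rings A, B and C come intact from apigenin (methylation, C6 iodination, methylation). The saturated dione ring is attached at C6 by palladium-catalysed enolate arylation and dehydrogenated to the resorcinol ring. The lactone ring is closed last by formylation, Wittig olefination and lactonisation, and BBr3 frees the phenols.
- Stereochemistry: the target has no stereocentre; the tetra-ortho-oxygenated biaryl axis bears no descriptor and is formed without control.

Key step: step 4

**Route**

Step 1
Reactants: 1 apigenin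
Product: 2 5-hydroxy-7,4'-dimethoxyflavone
Conditions: Me2SO4 (2.2 equiv), K2CO3 (3 equiv), acetone, reflux
Reagents that add atoms: dimethyl sulfate, COS(=O)(=O)OC
Why: Williamson O-methylation takes the acidic 7-OH and 4'-OH, while the 5-OH, hydrogen-bonded to the C4 carbonyl, reacts slowest and should stay free with a limited charge of reagent.

Step 2
Reactants: 2 5-hydroxy-7,4'-dimethoxyflavone
Product: 3 5-hydroxy-6-iodo-7,4'-dimethoxyflavone
Conditions: I2 (1.1 equiv), TlOAc (1.2 equiv), CH2Cl2, rt
Reagents that add atoms: iodine, II
Why: Electrophilic aromatic iodination through the monovalent thallium phenoxide should deliver iodine ortho to the free 5-OH, at C6 and not C8, the established regiochemistry for 5-hydroxy-7-alkoxyflavones.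

Step 3
Reactants: 3 5-hydroxy-6-iodo-7,4'-dimethoxyflavone
Product: 4 6-iodo-5,7,4'-trimethoxyflavone
Conditions: Me2SO4 (3 equiv), K2CO3 (excess), acetone, prolonged reflux
Reagents that add atoms: dimethyl sulfate, COS(=O)(=O)OC
Why: Williamson methylation under forcing conditions caps the chelated phenol, which would otherwise be deprotonated by the base of the coupling, and leaves the aryl iodide untouched.

Step 4
Reactants: 4 6-iodo-5,7,4'-trimethoxyflavone; 5 cyclohexane-1,3-dione
Product: 7 3-hydroxy-2-(5,7,4'-trimethoxyflavon-6-yl)cyclohex-2-en-1-one, via potassium enolate 6 (not isolated)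
Conditions: 5 (1.5 equiv), Pd(OAc)2 (5 mol%), 2-di-tert-butylphosphino-2',4',6'-triisopropylbiphenyl (10 mol%), K3PO4 (3 equiv), 1,4-dioxane, 100 °C, argon; then 1 M HCl
Reagents that add atoms: none
Why: Zerovalent palladium, generated in the flask from Pd(OAc)2 and the bulky biarylphosphine, inserts into the C6–I bond of 4; the potassium enolate of 5 replaces iodide on divalent palladium and binds through C2, and reductive elimination forges the bond between flavone C6 and dione C2 that later becomes the C6–C8 biaryl bond. The closest known reaction type is the palladium-catalysed alpha-arylation of cyclic 1,3-diones with 2,6-disubstituted aryl halides (Buchwald–Hartwig-type enolate arylation). No ring is closed and no stereocentre is created; the dione ring is carried in as the future coumarin benzene ring. The step needs attachment at C6 rather than C8, which the position of the iodine fixes, and C- rather than O-arylation, which the bulky electron-rich phosphine secures by favouring the carbon-bound enolate and fast C–C reductive elimination. Because the carbon nucleophile is sp2-hybridised and has only carbonyl oxygens as neighbours, it is far less encumbered than an ortho,ortho-dialkoxyaryl boron reagent, and the sluggish transmetalation and protodeboronation of such reagents do not arise. The product rests in the flask as its delocalised potassium enolate 6, which resists a second arylation and is released as enol 7 on acidification.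

Step 5
Reactants: 7 3-hydroxy-2-(5,7,4'-trimethoxyflavon-6-yl)cyclohex-2-en-1-one
Product: 8 6-(2,6-dihydroxyphenyl)-5,7,4'-trimethoxyflavone
Conditions: 10% Pd/C (10 mol% Pd), K2CO3 (0.2 equiv), ethylene (1 atm), N,N-dimethylacetamide, 130 °C
Reagents that add atoms: none
Why: Catalytic transfer dehydrogenation of a cyclohexane-1,3-dione to a resorcinol removes one molecule of hydrogen from the C4–C5 edge of the dione ring, and tautomerisation gives the arene; ethylene as acceptor keeps hydrogen away from the pyrone C2=C3 bond.

Step 6
Reactants: 8 6-(2,6-dihydroxyphenyl)-5,7,4'-trimethoxyflavone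
Product: 10 2,4-dihydroxy-3-(5,7,4'-trimethoxyflavon-6-yl)benzaldehyde, via aryl iminium chloride 9 (not isolated)
Conditions: (chloromethylene)dimethyliminium chloride (1.3 equiv), MeCN, 0 °C to rt; then H2O, 50 °C
Reagents that add atoms: (chloromethylene)dimethyliminium chloride, C[N+](C)=CCl.[Cl-]; water, O
Why: Vilsmeier–Haack formylation should occur on the free resorcinol ring, by far the most nucleophilic arene in 8, at C4 or C6, which are equivalent (each ortho to one hydroxyl and para to the other); the iminium group of 9 deactivates the ring against a second attack before hydrolysis.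

Step 7
Reactants: 10 2,4-dihydroxy-3-(5,7,4'-trimethoxyflavon-6-yl)benzaldehyde; 11 ethyl (triphenylphosphoranylidene)acetate
Product: 14 6-(7-hydroxycoumarin-8-yl)-5,7,4'-trimethoxyflavone, via E-cinnamate ester 12 (not isolated), via Z-cinnamate ester 13 (not isolated)
Conditions: 11 (1.3 equiv), N,N-diethylaniline, reflux (ca. 215 °C), N2
Reagents that add atoms: none
Why: Wittig olefination of the salicylaldehyde with the stabilised ylide is followed at this temperature by E/Z equilibration of the cinnamate and lactonisation through the ortho hydroxyl, a standard one-flask coumarin synthesis; the other hydroxyl, para to the former formyl carbon, cannot cyclise and becomes the 7-OH.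

Step 8
Reactants: 14 6-(7-hydroxycoumarin-8-yl)-5,7,4'-trimethoxyflavone
Product: 15 5,7-dihydroxy-6-(7-hydroxy-2-oxo-2H-chromen-8-yl)-2-(4-hydroxyphenyl)-4H-chromen-4-one (target CNP0223343.0)
Conditions: BBr3 (10 equiv), CH2Cl2, −78 °C to rt; then ice-water
Reagents that add atoms: none
Why: Lewis-acid ether cleavage with BBr3 removes the 5-, 7- and 4'-methyl groups while lactone and pyrone survive, and the absence of hot protic acid avoids the Wessely–Moser ring opening and reclosure that would move the aryl group from C6 to C8.

**Compound list**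

1 | apigenin (5,7,4'-trihydroxyflavone) | O=c1cc(-c2ccc(O)cc2)oc2cc(O)cc(O)c12 | starting material
2 | 5-hydroxy-7,4'-dimethoxyflavone | COc1ccc(-c2cc(=O)c3c(O)cc(OC)cc3o2)cc1 | intermediate
3 | 5-hydroxy-6-iodo-7,4'-dimethoxyflavone | COc1ccc(-c2cc(=O)c3c(O)c(I)c(OC)cc3o2)cc1 | intermediate
4 | 6-iodo-5,7,4'-trimethoxyflavone | COc1ccc(-c2cc(=O)c3c(OC)c(I)c(OC)cc3o2)cc1 | intermediate
5 | cyclohexane-1,3-dione | O=C1CCCC(=O)C1 | starting material
6 | potassium 3-oxo-2-(5,7,4'-trimethoxyflavon-6-yl)cyclohex-1-en-1-olate | COc1ccc(-c2cc(=O)c3c(OC)c(C4=C([O-])CCCC4=O)c(OC)cc3o2)cc1.[K+] | intermediate (not isolated)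
7 | 3-hydroxy-2-(5,7,4'-trimethoxyflavon-6-yl)cyclohex-2-en-1-one (enol form of the 2-aryl-1,3-dione) | COc1ccc(-c2cc(=O)c3c(OC)c(C4=C(O)CCCC4=O)c(OC)cc3o2)cc1 | intermediate
8 | 6-(2,6-dihydroxyphenyl)-5,7,4'-trimethoxyflavone | COc1ccc(-c2cc(=O)c3c(OC)c(-c4c(O)cccc4O)c(OC)cc3o2)cc1 | intermediate
9 | N-{[2,4-dihydroxy-3-(5,7,4'-trimethoxyflavon-6-yl)phenyl]methylidene}-N-methylmethanaminium chloride | COc1ccc(-c2cc(=O)c3c(OC)c(-c4c(O)ccc(C=[N+](C)C)c4O)c(OC)cc3o2)cc1.[Cl-] | intermediate (not isolated)
10 | 2,4-dihydroxy-3-(5,7,4'-trimethoxyflavon-6-yl)benzaldehyde | COc1ccc(-c2cc(=O)c3c(OC)c(-c4c(O)ccc(C=O)c4O)c(OC)cc3o2)cc1 | intermediate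
11 | ethyl (triphenylphosphoranylidene)acetate | CCOC(=O)C=P(c1ccccc1)(c1ccccc1)c1ccccc1 | starting material
12 | ethyl (E)-3-[2,4-dihydroxy-3-(5,7,4'-trimethoxyflavon-6-yl)phenyl]prop-2-enoate | CCOC(=O)/C=C/c1ccc(O)c(-c2c(OC)cc3oc(-c4ccc(OC)cc4)cc(=O)c3c2OC)c1O | intermediate (not isolated)
13 | ethyl (Z)-3-[2,4-dihydroxy-3-(5,7,4'-trimethoxyflavon-6-yl)phenyl]prop-2-enoate | CCOC(=O)/C=C\c1ccc(O)c(-c2c(OC)cc3oc(-c4ccc(OC)cc4)cc(=O)c3c2OC)c1O | intermediate (not isolated)
14 | 6-(7-hydroxy-2-oxo-2H-chromen-8-yl)-5,7,4'-trimethoxyflavone | COc1ccc(-c2cc(=O)c3c(OC)c(-c4c(O)ccc5ccc(=O)oc45)c(OC)cc3o2)cc1 | intermediate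
15 | 5,7-dihydroxy-6-(7-hydroxy-2-oxo-2H-chromen-8-yl)-2-(4-hydroxyphenyl)-4H-chromen-4-one | O=c1ccc2ccc(O)c(-c3c(O)cc4oc(-c5ccc(O)cc5)cc(=O)c4c3O)c2o1 | target

**Step count**

Total steps: 8. Longest linear sequence: 8 steps (1 to 15); 5 and 11 are bought.

**Steps most likely to fail**

Step 4. Reductive elimination at the doubly ortho-substituted aryl–palladium centre may be outrun by hydrodeiodination or by O-arylation of the enolate. The fallback sets out from 4 and returns at 8, making the same C6–aryl bond with an aromatic partner. Commercial 1,3-bis(benzyloxy)benzene would be lithiated between the two ether oxygens (n-BuLi, THF, 0 °C), trapped with B(OMe)3 and hydrolysed with dilute acid to 2,6-bis(benzyloxy)phenylboronic acid F1. Suzuki–Miyaura coupling of F1 with 4 (Pd(OAc)2, 2-dicyclohexylphosphino-2',6'-dimethoxybiphenyl, K3PO4, toluene–water, 100 °C) should give 6-[2,6-bis(benzyloxy)phenyl]-5,7,4'-trimethoxyflavone F2. Hydrogenolysis of the benzyl ethers (H2, Pd/C, EtOAc–MeOH, rt) would then uncover resorcinol 8, bypassing 7.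

Step 5. Dehydrogenation on the metal surface may stall because the chelating dione and the resorcinol bind the catalyst, or hydrogen may be passed to the pyrone double bond instead of to ethylene. The fallback sets out from 7 and returns at 8 without a metal surface. Treatment of 7 with TMSOTf and Et3N (CH2Cl2, 0 °C) should give 6-[2,6-bis(trimethylsilyloxy)cyclohexa-1,5-dien-1-yl]-5,7,4'-trimethoxyflavone F3. Oxidation of this electron-rich diene with DDQ (dioxane, rt) should give 6-[2,6-bis(trimethylsilyloxy)phenyl]-5,7,4'-trimethoxyflavone F4, and dilute HCl in THF would cleave the silyl ethers to 8.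

Step 6. The chloroiminium reagent may be consumed by O-formylation of the two phenols or by attack at the pyrone carbonyl, or a second formylation may follow at the other equivalent position. The fallback sets out from 8 and returns at 14, skipping the aldehyde stage. Heating 8 with ethyl propiolate and ZnCl2 (dioxane, 100 °C) is a Pechmann-type annulation in which C4 of the resorcinol ring adds to the alkyne and the neighbouring hydroxyl closes the lactone with loss of ethanol, which should give 14 directly.

**Further compounds**

F1 | step 4 | 2,6-bis(benzyloxy)phenylboronic acid | OB(O)c1c(OCc2ccccc2)cccc1OCc1ccccc1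
F2 | step 4 | 6-[2,6-bis(benzyloxy)phenyl]-5,7,4'-trimethoxyflavone | COc1ccc(-c2cc(=O)c3c(OC)c(-c4c(OCc5ccccc5)cccc4OCc4ccccc4)c(OC)cc3o2)cc1
F3 | step 5 | 6-[2,6-bis(trimethylsilyloxy)cyclohexa-1,5-dien-1-yl]-5,7,4'-trimethoxyflavone | COc1ccc(-c2cc(=O)c3c(OC)c(C4=C(O[Si](C)(C)C)CCC=C4O[Si](C)(C)C)c(OC)cc3o2)cc1
F4 | step 5 | 6-[2,6-bis(trimethylsilyloxy)phenyl]-5,7,4'-trimethoxyflavone | COc1ccc(-c2cc(=O)c3c(OC)c(-c4c(O[Si](C)(C)C)cccc4O[Si](C)(C)C)c(OC)cc3o2)cc1
F0 | step 6 | none | none
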